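**Plan**

- Retrosynthesis: the five benzyl ethers and the tert-butyl ester are removed and ring A is taken back to its dihydro form; the first cut is then the C4–O4 bond of ring A (ring carbon to the ester oxygen of the ring B carboxyl), the second the acyl C–O bond of the ring C–ring B ester.
- Enabling feature: ring A (C1–C6; carboxyl on C1, hydroxyls on C3 and C5, acylated O4 on C4) is the dehydro form of a 4-acyloxycyclohexane-3,5-dione, and C4, the only carbon between both carbonyls, is the only one that can carry a diazo group.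
- Forward: no ring is formed; the ring C acid chloride is esterified with the ring B phenol aldehyde, the aldehyde is oxidised to the acid, and this acid is joined to the ring A diazodione by rhodium carbenoid O–H insertion at C4.
- Ring A is then aromatised by one dehydrogenation; acid cleaves the tert-butyl ester and hydrogenolysis the benzyl ethers.
- Stereochemistry: the target has no stereocentre; C1 of the insertion product is stereogenic only in its enol form, is racemic, and disappears on aromatisation.

Key step: step 9

Assumption: 3,4,5-tris(benzyloxy)benzoic acid is taken as a purchased material, and an aryl ester flanked by free phenols is taken to hold its position as long as the medium stays neutral to acidic, so no step after the aromatisation uses base.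

**Route**

Step 1
Reactants: 1 3,5-dihydroxybenzoic acid
Product: 2 tert-butyl 3,5-dihydroxybenzoate
Conditions: Me2NCH(OtBu)2, PhMe, 80 °C
Reagents that add atoms: N,N-dimethylformamide di-tert-butyl acetal, CN(C)C(OC(C)(C)C)OC(C)(C)C
Why: Alkylative esterification with a formamide acetal, in which the carboxylate is tert-butylated while the much less acidic phenols stay free; the tert-butyl ester is chosen because it survives the basic, reductive and carbenoid steps ahead and leaves at the end with acid.

Step 2
Reactants: 2 tert-butyl 3,5-dihydroxybenzoate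
Product: 3 tert-butyl 3,5-dioxocyclohexane-1-carboxylate
Conditions: HCO2Na, 10% Pd/C, H2O–iPrOH, 60 °C
Reagents that add atoms: none
Why: Palladium-catalysed transfer hydrogenation of a resorcinol, which should stop at the 1,3-dione because the product is held as its enolate and resists further reduction, while the tert-butyl ester is inert to the mildly basic aqueous formate.

Step 3
Reactants: 3 tert-butyl 3,5-dioxocyclohexane-1-carboxylate
Product: 4 tert-butyl 4-diazo-3,5-dioxocyclohexane-1-carboxylate
Conditions: 4-AcNHC6H4SO2N3, Et3N, MeCN, 0 °C to rt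
Reagents that add atoms: 4-acetamidobenzenesulfonyl azide, CC(=O)Nc1ccc(cc1)S(=O)(=O)N=[N+]=[N-]
Why: Regitz diazo transfer, in which the dione enolate attacks the terminal azide nitrogen through C4, the only doubly activated carbon, and the adduct collapses to the diazodione and the sulfonamide.

Step 4
Reactants: 5 3,4,5-trihydroxybenzaldehyde
Product: 6 3,4,5-tris(benzyloxy)benzaldehyde
Conditions: BnBr, K2CO3, DMF, rt, under N2
Reagents that add atoms: benzyl bromide, BrCc1ccccc1
Why: Williamson ether synthesis on all three phenols, with air excluded to protect the pyrogallol unit until it is fully alkylated; the aldehyde is untouched.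

Step 5
Reactants: 6 3,4,5-tris(benzyloxy)benzaldehyde
Product: 7 3,5-bis(benzyloxy)-4-hydroxybenzaldehyde
Conditions: MgBr2·OEt2, PhMe–Et2O, reflux
Reagents that add atoms: none
Why: Lewis-acid-mediated regioselective dealkylation of the central ether of a 3,4,5-trialkoxybenzaldehyde, in which magnesium is chelated by O4 and a neighbouring oxygen, bromide opens the benzylic C–O bond of the most crowded ether whose phenoxide (para to the formyl group) is the best leaving group, and the magnesium phenoxide formed shields the flanking ethers from further cleavage.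

Step 6
Reactants: 8 3,4,5-tris(benzyloxy)benzoic acid
Product: 9 3,4,5-tris(benzyloxy)benzoyl chloride
Conditions: (COCl)2, cat. DMF, CH2Cl2, 0 °C to rt
Reagents that add atoms: oxalyl chloride, O=C(Cl)C(=O)Cl
Why: Acid chloride formation through the Vilsmeier-type chloroiminium salt from oxalyl chloride and catalytic DMF, conditions that aryl benzyl ethers tolerate at room temperature.

Step 7
Reactants: 7 3,5-bis(benzyloxy)-4-hydroxybenzaldehyde; 9 3,4,5-tris(benzyloxy)benzoyl chloride
Product: 10 2,6-bis(benzyloxy)-4-formylphenyl 3,4,5-tris(benzyloxy)benzoate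
Conditions: Et3N, DMAP (cat.), CH2Cl2, 0 °C to rt
Reagents that add atoms: none
Why: DMAP-catalysed acylation through the acylpyridinium ion of a hindered but acidic phenol that has only O4 free, so the ring C–ring B ester forms at a defined oxygen.

Step 8
Reactants: 10 2,6-bis(benzyloxy)-4-formylphenyl 3,4,5-tris(benzyloxy)benzoate
Product: 11 3,5-bis(benzyloxy)-4-{[3,4,5-tris(benzyloxy)benzoyl]oxy}benzoic acid
Conditions: NaClO2, NaH2PO4, 2-methyl-2-butene, tBuOH–THF–H2O, rt
Reagents that add atoms: sodium chlorite, [Na+].[O-]Cl=O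
Why: Pinnick oxidation, in which chlorous acid adds to the aldehyde and fragments to the carboxylic acid near pH 4, where the aryl ester and the benzyl ethers are stable, and the alkene traps hypochlorous acid.

Step 9
Reactants: 4 tert-butyl 4-diazo-3,5-dioxocyclohexane-1-carboxylate; 11 3,5-bis(benzyloxy)-4-{[3,4,5-tris(benzyloxy)benzoyl]oxy}benzoic acid
Product: 12 tert-butyl 4-{[3,5-bis(benzyloxy)-4-{[3,4,5-tris(benzyloxy)benzoyl]oxy}benzoyl]oxy}-3-hydroxy-5-oxocyclohex-3-ene-1-carboxylate (enol tautomer of the 4-acyloxy-3,5-dione, racemic at C1)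
Conditions: Rh2(OAc)4 (2 mol %), ClCH2CH2Cl, 40 °C, slow addition of 4 to a slight excess of 11
Reagents that add atoms: none
Why: Rh2(OAc)4 expels dinitrogen from 4 to give a divalent rhodium carbenoid that is electrophilic at C4; the hydroxyl oxygen of acid 11 adds to it and proton transfer within the oxonium ylide forms the C4–O4 bond, after which the 2-acyloxy-1,3-dione enolises to 12. The closest known reaction type is the Rh2(OAc)4-catalysed O–H insertion of 2-diazo-1,3-dicarbonyl compounds into carboxylic acids. No ring is closed and no stereocentre of the target is set, since C1 of 12 is stereogenic only in the enol form, is racemic and vanishes on aromatisation. Regioselectivity for O4 over O3 and O5 is built into the substrate, because only C4 lies between two carbonyl groups and can hold the diazo group, and because a shift of the acyl group to O3 would exchange a vinylogous acid for a vinylogous anhydride. Chemoselectivity is needed against Wolff ring contraction, attack of the carbenoid on the benzyl arenes and a second insertion into the enol O–H of 12; the acidity of the carboxylic acid, mild heating and slow addition of the diazodione to excess acid should favour the wanted insertion.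

Step 10
Reactants: 12 tert-butyl 4-acyloxy-3-hydroxy-5-oxocyclohex-3-ene-1-carboxylate (acyl = protected ring C–ring B unit)
Product: 13 tert-butyl 4-{[3,5-bis(benzyloxy)-4-{[3,4,5-tris(benzyloxy)benzoyl]oxy}benzoyl]oxy}-3,5-dihydroxybenzoate
Conditions: Pd(O2CCF3)2 (10 mol %), DMSO (20 mol %), O2 (1 atm), AcOH–EtOAc, 70 °C
Reagents that add atoms: none
Why: Aerobic palladium-catalysed α,β-dehydrogenation of a cyclic ketone, the catalytic relative of the Saegusa–Ito oxidation, in which a divalent palladium enolate at C2 loses the ester-activated C1 hydrogen by β-hydride elimination to give an enone that is the keto tautomer of the resorcinol and aromatises at once, so one dehydrogenation suffices and the acidic medium keeps the acyl group on O4.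

Step 11
Reactants: 13 tert-butyl 4-acyloxy-3,5-dihydroxybenzoate (acyl = protected ring C–ring B unit)
Product: 14 4-{[3,5-bis(benzyloxy)-4-{[3,4,5-tris(benzyloxy)benzoyl]oxy}benzoyl]oxy}-3,5-dihydroxybenzoic acid
Conditions: CF3CO2H, CH2Cl2, 0 °C to rt
Reagents that add atoms: none
Why: Acidolysis of the tert-butyl ester with loss of the tert-butyl cation as isobutene, under which aryl esters and benzyl ethers on acyl-substituted rings should hold and phenoxide-mediated acyl migration from O4 to O3 is suppressed.

Step 12
Reactants: 14 4-acyloxy-3,5-dihydroxybenzoic acid with five benzyl ethers on rings B and C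
Product: 15 3,5-dihydroxy-4-{[3,5-dihydroxy-4-(3,4,5-trihydroxybenzoyloxy)benzoyl]oxy}benzoic acid (target)
Conditions: H2 (1 atm), 10% Pd/C, THF, rt
Reagents that add atoms: none
Why: Hydrogenolysis of the five benzyl ethers over palladium on carbon under base-free conditions, in which both aryl ester bonds are inert and the free carboxylic acid keeps the medium acidic enough to hold the esters on the central oxygens.

**Compound list**

1 | 3,5-dihydroxybenzoic acid | O=C(O)c1cc(O)cc(O)c1 | starting material
2 | tert-butyl 3,5-dihydroxybenzoate | CC(C)(C)OC(=O)c1cc(O)cc(O)c1 | intermediate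
3 | tert-butyl 3,5-dioxocyclohexane-1-carboxylate | CC(C)(C)OC(=O)C1CC(=O)CC(=O)C1 | intermediate
4 | tert-butyl 4-diazo-3,5-dioxocyclohexane-1-carboxylate | CC(C)(C)OC(=O)C1CC(=O)C(=[N+]=[N-])C(=O)C1 | intermediate
5 | 3,4,5-trihydroxybenzaldehyde | O=Cc1cc(O)c(O)c(O)c1 | starting material
6 | 3,4,5-tris(benzyloxy)benzaldehyde | O=Cc1cc(OCc2ccccc2)c(OCc2ccccc2)c(OCc2ccccc2)c1 | intermediate
7 | 3,5-bis(benzyloxy)-4-hydroxybenzaldehyde | O=Cc1cc(OCc2ccccc2)c(O)c(OCc2ccccc2)c1 | intermediate
8 | 3,4,5-tris(benzyloxy)benzoic acid | O=C(O)c1cc(OCc2ccccc2)c(OCc2ccccc2)c(OCc2ccccc2)c1 | starting material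
9 | 3,4,5-tris(benzyloxy)benzoyl chloride | O=C(Cl)c1cc(OCc2ccccc2)c(OCc2ccccc2)c(OCc2ccccc2)c1 | intermediate
10 | 2,6-bis(benzyloxy)-4-formylphenyl 3,4,5-tris(benzyloxy)benzoate | O=Cc1cc(OCc2ccccc2)c(OC(=O)c2cc(OCc3ccccc3)c(OCc3ccccc3)c(OCc3ccccc3)c2)c(OCc2ccccc2)c1 | intermediate
11 | 3,5-bis(benzyloxy)-4-{[3,4,5-tris(benzyloxy)benzoyl]oxy}benzoic acid | O=C(O)c1cc(OCc2ccccc2)c(OC(=O)c2cc(OCc3ccccc3)c(OCc3ccccc3)c(OCc3ccccc3)c2)c(OCc2ccccc2)c1 | intermediate
12 | tert-butyl 4-{[3,5-bis(benzyloxy)-4-{[3,4,5-tris(benzyloxy)benzoyl]oxy}benzoyl]oxy}-3-hydroxy-5-oxocyclohex-3-ene-1-carboxylate (enol tautomer, racemic at C1) | CC(C)(C)OC(=O)C1CC(O)=C(OC(=O)c2cc(OCc3ccccc3)c(OC(=O)c3cc(OCc4ccccc4)c(OCc4ccccc4)c(OCc4ccccc4)c3)c(OCc3ccccc3)c2)C(=O)C1 | intermediate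
13 | tert-butyl 4-{[3,5-bis(benzyloxy)-4-{[3,4,5-tris(benzyloxy)benzoyl]oxy}benzoyl]oxy}-3,5-dihydroxybenzoate | CC(C)(C)OC(=O)c1cc(O)c(OC(=O)c2cc(OCc3ccccc3)c(OC(=O)c3cc(OCc4ccccc4)c(OCc4ccccc4)c(OCc4ccccc4)c3)c(OCc3ccccc3)c2)c(O)c1 | intermediate
14 | 4-{[3,5-bis(benzyloxy)-4-{[3,4,5-tris(benzyloxy)benzoyl]oxy}benzoyl]oxy}-3,5-dihydroxybenzoic acid | O=C(O)c1cc(O)c(OC(=O)c2cc(OCc3ccccc3)c(OC(=O)c3cc(OCc4ccccc4)c(OCc4ccccc4)c(OCc4ccccc4)c3)c(OCc3ccccc3)c2)c(O)c1 | intermediate
15 | 3,5-dihydroxy-4-{[3,5-dihydroxy-4-(3,4,5-trihydroxybenzoyloxy)benzoyl]oxy}benzoic acid | O=C(O)c1cc(O)c(OC(=O)c2cc(O)c(OC(=O)c3cc(O)c(O)c(O)c3)c(O)c2)c(O)c1 | target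

**Totals and risks**

Total step count: 12. Longest linear sequence: 8 steps (steps 4, 5, 7, 8, 9, 10, 11 and 12, from 3,4,5-trihydroxybenzaldehyde).

Steps most likely to fail:

1. Step 10 (aromatisation). The palladium catalyst may fail to turn over because the strongly enolised dione is palladated at C4, where no β-hydrogen is available. The acyl group may also drift from O4 to O3 once the ring A phenols are free at 70 °C. The fallback sets out from 12 and returns at 13. TBSOTf and Et3N in CH2Cl2 at 0 °C should convert 12 into the bis(silyl) dienol ether tert-butyl 4-acyloxy-3,5-bis(tert-butyldimethylsilyloxy)cyclohexa-2,4-diene-1-carboxylate F1. DDQ in CH2Cl2 at 0 °C should then abstract the C1 hydride, the cation being stabilised by both silyloxy groups, and proton loss from C6 should give the aromatic bis(silyl ether) tert-butyl 4-acyloxy-3,5-bis(tert-butyldimethylsilyloxy)benzoate F2. HF·pyridine in THF at 0 °C would free both phenols under acidic conditions to give 13.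

2. Step 9 (carbenoid O–H insertion). Dinitrogen loss from the doubly stabilised cyclic diazodione may be slow. The carbenoid may also be consumed by Wolff ring contraction, by addition to the benzyl arenes or by a second insertion into the enol O–H of the product. The fallback sets out from 3 and returns at 12. PhI(OAc)2 and KOH in MeOH at 0 °C should convert dione 3 into the phenyliodonium ylide tert-butyl 3-oxido-5-oxo-4-(phenyliodonio)cyclohex-3-ene-1-carboxylate F3. Heating F3 with acid 11 in MeCN should protonate C4 and let the carboxylate displace iodobenzene from that carbon, forming the same C4–O4 bond without a metal carbenoid.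

3. Step 5 (central debenzylation). Regiocontrol may be lost through cleavage of a flanking benzyl ether, or a second ether may be cleaved. The fallback sets out from 5, bypasses 6 and returns at 7. Allyl bromide and NaHCO3 in DMF at 40 °C should alkylate only the most acidic hydroxyl, para to the formyl group, to give 4-(allyloxy)-3,5-dihydroxybenzaldehyde F4. BnBr and K2CO3 in DMF would then give 4-(allyloxy)-3,5-bis(benzyloxy)benzaldehyde F5. Pd(PPh3)4 with morpholine in THF would remove the allyl group to give 7.

**Further compounds**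

F1 | step 10 | tert-butyl 4-{[3,5-bis(benzyloxy)-4-{[3,4,5-tris(benzyloxy)benzoyl]oxy}benzoyl]oxy}-3,5-bis(tert-butyldimethylsilyloxy)cyclohexa-2,4-diene-1-carboxylate (racemic) | CC(C)(C)OC(=O)C1C=C(O[Si](C)(C)C(C)(C)C)C(OC(=O)c2cc(OCc3ccccc3)c(OC(=O)c3cc(OCc4ccccc4)c(OCc4ccccc4)c(OCc4ccccc4)c3)c(OCc3ccccc3)c2)=C(O[Si](C)(C)C(C)(C)C)C1
F2 | step 10 | tert-butyl 4-{[3,5-bis(benzyloxy)-4-{[3,4,5-tris(benzyloxy)benzoyl]oxy}benzoyl]oxy}-3,5-bis(tert-butyldimethylsilyloxy)benzoate | CC(C)(C)OC(=O)c1cc(O[Si](C)(C)C(C)(C)C)c(OC(=O)c2cc(OCc3ccccc3)c(OC(=O)c3cc(OCc4ccccc4)c(OCc4ccccc4)c(OCc4ccccc4)c3)c(OCc3ccccc3)c2)c(O[Si](C)(C)C(C)(C)C)c1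
F3 | step 9 | tert-butyl 3-oxido-5-oxo-4-(phenyliodonio)cyclohex-3-ene-1-carboxylate (phenyliodonium ylide of 3) | CC(C)(C)OC(=O)C1CC([O-])=C([I+]c2ccccc2)C(=O)C1
F4 | step 5 | 4-(allyloxy)-3,5-dihydroxybenzaldehyde | O=Cc1cc(O)c(OCC=C)c(O)c1
F5 | step 5 | 4-(allyloxy)-3,5-bis(benzyloxy)benzaldehyde | O=Cc1cc(OCc2ccccc2)c(OCC=C)c(OCc2ccccc2)c1
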